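**Plan**

1. Numbering: chroman O1, C2, C3, C4, C4a, C5–C8, C8a; cyclopentane C2–C3–C1'–C2'–C3' (C3' is the spiro carbon); cyclohexene C3'–C2''H=C3''(i-Pr)–C4''–C5''–C6''H(CH3).
2. Enabling feature: the cyclopentane is fused to the pyran across C2–C3 and spiro-joined at C3' to a cyclohexene whose C2''=C3'' bond is allylic to C3'. This is the carbonylative [2+2+1] adduct of an arene-tethered propargyl alkyne, CO and the enol-ether alkene of an aryl dienyl ether.
3. Retrosynthesis: remove both CHO groups and both O-methyl groups; cut C4–isobutyl (back to a C4 ketone, then C4H2), C3–CH3 and the C2' carbonyl; cut C2–C3, C3'–C2' and C2'–C1' in one operation; finally cut the aryl O–CH= bond and the benzylic C–C(alkyne) bond.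
4. Forward: the cyclohexane ring is bought as (−)-menthone and the arene as 2-hydroxy-4,6-dimethoxybenzaldehyde; they are joined through the enol-ether oxygen; pyran and cyclopentenone then close together; C3 methylation, deoxygenation, C4 elaboration, diformylation and demethylation follow.
5. Stereochemistry: C6'' comes from menthone; the (E) enol ether from a reversible addition–elimination; C2 and C3' from the cyclocarbonylation (suprafacial addition, metal anti to the pseudoaxial C6'' methyl); C3 from Me2CuLi attack on the C2–H face; C4 from hydride delivery on the convex face of the cis-fused bicycle.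

Key step: step 9

Remark: commercial (−)-menthone containing isomenthone can be used as such, because both epimers share the (5R) methyl centre and the isopropyl-bearing centre becomes sp2 in step 6.

Step 1
Reactants: 1 2-hydroxy-4,6-dimethoxybenzaldehyde; 2 ethynyltrimethylsilane
Product: 3 (±)-2-[1-hydroxy-3-(trimethylsilyl)prop-2-yn-1-yl]-3,5-dimethoxyphenol
Conditions: 2 (2.3 equiv), n-BuLi (2.2 equiv), THF, −78 °C; add 1, −78 → 0 °C; aq. NH4Cl; crude product used directly
Reagents that add atoms: none
Why: 1,2-addition of lithium (trimethylsilyl)acetylide to the aldehyde, in which the first equivalent deprotonates the phenol and the second adds to the carbonyl; the racemic carbinol centre is removed in step 2.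

Step 2
Reactants: 3 (±)-2-[1-hydroxy-3-(trimethylsilyl)prop-2-yn-1-yl]-3,5-dimethoxyphenol
Product: 4 3,5-dimethoxy-2-[3-(trimethylsilyl)prop-2-yn-1-yl]phenol
Conditions: Et3SiH (3 equiv), CF3CO2H (3 equiv), CH2Cl2, −20 → 0 °C
Reagents that add atoms: none
Why: ionic hydrogenation, in which acid ionises the benzylic, propargylic alcohol and Et3SiH delivers hydride to the benzylic carbon, where the three ring oxygens concentrate the positive charge, so the propargyl arene and not the allene should form.

Step 3
Reactants: 5 (−)-menthone, (2S,5R)-5-methyl-2-(propan-2-yl)cyclohexan-1-one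
Product: 6 (2Z,3R)-2-(hydroxymethylidene)-3-methyl-6-(propan-2-yl)cyclohexan-1-one (hydrogen-bonded enol of the β-keto aldehyde; C6 epimers)
Conditions: NaH, HCO2Et, cat. EtOH, THF, 0 °C → rt; aq. HCl
Reagents that add atoms: ethyl formate, CCOC=O
Why: crossed Claisen condensation (formylation) takes place only at the α-CH2 group, the one position that can give the stabilised hydroxymethylene enolate, and leaves the adjacent methyl stereocentre untouched.

Step 4
Reactants: 6 (2Z,3R)-2-(hydroxymethylidene)-3-methyl-6-(propan-2-yl)cyclohexan-1-one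
Product: 7 (2E,3R)-2-(chloromethylidene)-3-methyl-6-(propan-2-yl)cyclohexan-1-one (C6 epimers)
Conditions: (COCl)2, cat. DMF, CH2Cl2, 0 °C → rt
Reagents that add atoms: oxalyl chloride, ClC(=O)C(Cl)=O
Why: the vinylogous acid is converted into the vinylogous acid chloride (β-chloro enone) by the usual oxalyl chloride activation with loss of CO, CO2 and HCl.

Step 5
Reactants: 4 3,5-dimethoxy-2-[3-(trimethylsilyl)prop-2-yn-1-yl]phenol; 7 (2E,3R)-2-(chloromethylidene)-3-methyl-6-(propan-2-yl)cyclohexan-1-one
Product: 8 (2E,3R)-2-({3,5-dimethoxy-2-[3-(trimethylsilyl)prop-2-yn-1-yl]phenoxy}methylidene)-3-methyl-6-(propan-2-yl)cyclohexan-1-one (C6 epimers)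
Conditions: K2CO3, acetone, rt
Reagents that add atoms: none
Why: addition–elimination (vinylogous acyl substitution) of the phenoxide on the β-chloro enone, in which reversible conjugate addition lets the product settle in the (E) geometry with the aryloxy group anti to the carbonyl while the neighbouring methyl group turns pseudoaxial to escape allylic strain.

Step 6
Reactants: 8 (E)-aryloxymethylidene ketone
Product: 9 (5R,6E)-6-({3,5-dimethoxy-2-[3-(trimethylsilyl)prop-2-yn-1-yl]phenoxy}methylidene)-5-methyl-2-(propan-2-yl)cyclohex-1-en-1-yl trifluoromethanesulfonate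
Conditions: KN(SiMe3)2, THF, −78 °C; PhNTf2, −78 → 0 °C; aq. NH4Cl
Reagents that add atoms: N-phenylbis(trifluoromethanesulfonimide), O=S(=O)(N(c1ccccc1)S(=O)(=O)C(F)(F)F)C(F)(F)F
Why: deprotonation at the only enolisable position (the isopropyl-bearing α-carbon) and O-sulfonylation of the cross-conjugated enolate give the enol triflate and erase the undefined stereocentre.

Step 7
Reactants: 9 dienyl triflate
Product: 10 1-{(E)-[(6R)-6-methyl-3-(propan-2-yl)cyclohex-2-en-1-ylidene]methoxy}-3,5-dimethoxy-2-[3-(trimethylsilyl)prop-2-yn-1-yl]benzene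
Conditions: Pd(OAc)2 (5 mol %), PPh3, HCO2H, Et3N, DMF, 60 °C
Reagents that add atoms: none
Why: palladium-catalysed formate reduction of an enol triflate (oxidative addition to zerovalent palladium, decarboxylative hydride transfer from formate, reductive elimination) replaces OTf by H with retention of the enol-ether geometry, and the silyl cap keeps the alkyne out of the coupling.

Step 8
Reactants: 10 silyl-protected dienyl ether
Product: 11 1-{(E)-[(6R)-6-methyl-3-(propan-2-yl)cyclohex-2-en-1-ylidene]methoxy}-3,5-dimethoxy-2-(prop-2-yn-1-yl)benzene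
Conditions: K2CO3 (cat.), MeOH/THF, rt
Reagents that add atoms: none
Why: base-catalysed methanolysis of the alkynyl C–Si bond, under conditions that leave the enol ether intact and are too mild to isomerise the propargyl arene.

Step 9
Reactants: 11 (E)-dienyl 2-propargyl-3,5-dimethoxyphenyl ether; 12 carbon monoxide
Product: 13 spiro cyclopentenone (2R,3'S,6''R): 5,7-dimethoxychroman fused across C2–C3 to a cyclopent-2-enone (C3=C1'H, C2'=O) whose C3' is the spiro atom of the 3''-isopropyl-6''-methylcyclohex-2''-ene; C4 is CH2; O1 and C6'' cis on the five-membered ring, C2' trans to the 6''-methyl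
Conditions: [RhCl(CO)2]2 (5 mol %), CO (1 atm), 1,2-dichloroethane (0.02 M), 80 °C
Reagents that add atoms: none
Why: Proposed new method: oxidative cyclisation of the alkyne and the enol-ether alkene on monovalent rhodium should give a rhodacyclopentene whose Rh–C3' bond is held as an η3-allyl by the C2''=C3'' alkene, after which CO insertion and reductive elimination release the enone. The closest known reactions are the [RhCl(CO)2]2-catalysed dienyl Pauson–Khand reaction and Pauson–Khand reactions of arene-tethered enynes, neither of which has been shown for an enol-ether diene whose reacting alkene carbon is fully substituted. The pyran closes as the six-membered tether ring of the 1,7-enyne when C2–C3 forms in the oxidative cyclisation, and the cyclopentenone closes in the carbonylative [2+2+1] event through the C3'–C2' and C2'–C1' bonds. C2 and C3' are created together by suprafacial addition across the (E)-alkene, which places O1 and C6'' cis on the new five-membered ring. Their absolute sense is dictated by the C6'' methyl group, which allylic 1,3-strain with the aryloxy group forces pseudoaxial so that rhodium binds the opposite alkene face. The step needs [2+2+1] to prevail over [4+2] cycloaddition and over β-aryloxy elimination: the ring-locked transoid diene cannot act as a 4π partner, and in the fused metallacycle the Rh–C3'–C2–O1 unit cannot become syn-coplanar.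

Step 10
Reactants: 13 spiro cyclopentenone
Product: 15 (2R,3R,3'S,6''R)-3-methyl cyclopentanone (as 13 but C3 quaternary with CH3 cis to C2–H, C1' = CH2, C2' = C=O), via silyl enol ether 14 (not isolated)
Conditions: Me2CuLi (from MeLi, CuI), Me3SiCl, THF, −78 → −20 °C; aq. NH4Cl, then 1 M HCl/THF, 0 °C
Reagents that add atoms: methyllithium, [Li]C
Why: Me3SiCl-accelerated conjugate addition of Me2CuLi, in which methyl attacks C3 on the face of C2–H because the other face is covered by the folded benzopyran and by C6'', so the cis ring fusion is set and the silyl enol ether is hydrolysed on work-up.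

Step 11
Reactants: 15 3-methyl cyclopentanone
Product: 17 (2R,3S,3'R,6''R)-5,7-dimethoxy-3-methyl tetracycle with C1'H2, C2'H2 and C4H2, via hydrazone 16 (not isolated)
Conditions: N2H4·H2O, KOH, diethylene glycol, 130 °C then 200 °C, under N2
Reagents that add atoms: none
Why: Wolff–Kishner reduction (Huang-Minlon procedure), which is precedented for cyclopentanones flanked by a quaternary carbon and puts no stereocentre at risk because the spiro α-carbon carries no hydrogen.

Step 12
Reactants: 17 deoxygenated tetracycle
Product: 19 chroman-4-one (4-oxo derivative of 17), via benzylic alcohol 18 (not isolated)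
Conditions: DDQ (2.5 equiv), CH2Cl2/H2O (10:1), rt
Reagents that add atoms: water, O
Why: DDQ benzylic oxidation, in which hydride is abstracted from C4 (activated by the three ring oxygens), water captures the cation and a second hydride abstraction from the benzylic alcohol gives the ketone, while the isolated trisubstituted alkene is inert to DDQ.

Step 13
Reactants: 19 chroman-4-one
Product: 20 4-hydroxy-4-(2-methylpropyl) derivative of 17 (C4 epimers)
Conditions: i-BuLi, CeCl3, THF, −78 °C; aq. NH4Cl
Reagents that add atoms: isobutyllithium, [Li]CC(C)C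
Why: 1,2-addition of i-BuCeCl2 to a hindered, non-enolisable aryl ketone, the cerium reagent suppressing β-hydride reduction; the configuration of the new carbinol centre is irrelevant because it is ionised in step 14.

Step 14
Reactants: 20 tertiary benzylic alcohol
Product: 21 (2R,3S,4R,3'R,6''R)-4-(2-methylpropyl)-5,7-dimethoxy tetracycle, C4–H cis to C3–CH3 and C2–H
Conditions: Et3SiH (5 equiv), CF3CO2H (2 equiv), CH2Cl2, −40 → −10 °C
Reagents that add atoms: none
Why: ionic hydrogenation, in which the tertiary, triply oxygen-stabilised benzylic cation forms at low temperature and should accept hydride on the convex face of the cis-fused pyran–cyclopentane (the side of C3–CH3 and C2–H, away from the cyclopentane and C6''), placing isobutyl trans to the C3 methyl and pseudoaxial, clear of the C5 methoxy group, while the ring alkene is not protonated under these conditions.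

Step 15
Reactants: 21 4-isobutyl dimethyl ether
Product: 22 (2R,3S,4R,3'R,6''R)-5,7-dimethoxy-6,8-dicarbaldehyde
Conditions: Cl2CHOMe (6 equiv), TiCl4 (6 equiv), CH2Cl2, −78 → 0 °C; ice/water
Reagents that add atoms: dichloromethyl methyl ether, COC(Cl)Cl; water, O
Why: Rieche formylation, in which C6 and C8 are each ortho or para to three oxygens and are the most nucleophilic sites of the molecule, so twofold electrophilic substitution followed by hydrolysis of the α-chloro ethers should give the dialdehyde.

Step 16
Reactants: 22 dialdehyde dimethyl ether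
Product: 23 CNP0121396.1, (2R,3S,4R,3'R,6''R)-5,7-dihydroxy-6,8-dicarbaldehyde (target)
Conditions: NaSEt (6 equiv), DMF, 110 °C; aq. HCl
Reagents that add atoms: none
Why: nucleophilic demethylation (SN2 at methyl by ethanethiolate) accelerated by the ortho and para formyl groups, while the pyran oxygen sits on a neopentyl-type secondary carbon that the thiolate cannot attack and the basic medium spares the alkene.

**Compound list**

1 | 2-hydroxy-4,6-dimethoxybenzaldehyde | COc1cc(O)c(C=O)c(OC)c1 | starting material
2 | ethynyltrimethylsilane | C#C[Si](C)(C)C | starting material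
3 | (±)-2-[1-hydroxy-3-(trimethylsilyl)prop-2-yn-1-yl]-3,5-dimethoxyphenol | COc1cc(O)c(C(O)C#C[Si](C)(C)C)c(OC)c1 | intermediate
4 | 3,5-dimethoxy-2-[3-(trimethylsilyl)prop-2-yn-1-yl]phenol | COc1cc(O)c(CC#C[Si](C)(C)C)c(OC)c1 | intermediate
5 | (−)-menthone, (2S,5R)-5-methyl-2-(propan-2-yl)cyclohexan-1-one | C[C@@H]1CC[C@H](C(=O)C1)C(C)C | starting material
6 | (2Z,3R)-2-(hydroxymethylidene)-3-methyl-6-(propan-2-yl)cyclohexan-1-one (C6 epimers) | O/C=C1\C(=O)C(C(C)C)CC[C@H]1C | intermediate
7 | (2E,3R)-2-(chloromethylidene)-3-methyl-6-(propan-2-yl)cyclohexan-1-one (C6 epimers) | Cl/C=C1/C(=O)C(C(C)C)CC[C@H]1C | intermediate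
8 | (2E,3R)-2-({3,5-dimethoxy-2-[3-(trimethylsilyl)prop-2-yn-1-yl]phenoxy}methylidene)-3-methyl-6-(propan-2-yl)cyclohexan-1-one (C6 epimers) | C[Si](C)(C)C#CCc1c(OC)cc(OC)cc1O/C=C1/C(=O)C(C(C)C)CC[C@H]1C | intermediate
9 | (5R,6E)-6-({3,5-dimethoxy-2-[3-(trimethylsilyl)prop-2-yn-1-yl]phenoxy}methylidene)-5-methyl-2-(propan-2-yl)cyclohex-1-en-1-yl trifluoromethanesulfonate | C[Si](C)(C)C#CCc1c(OC)cc(OC)cc1O/C=C1/C(OS(=O)(=O)C(F)(F)F)=C(C(C)C)CC[C@H]1C | intermediate
10 | 1-{(E)-[(6R)-6-methyl-3-(propan-2-yl)cyclohex-2-en-1-ylidene]methoxy}-3,5-dimethoxy-2-[3-(trimethylsilyl)prop-2-yn-1-yl]benzene | C[Si](C)(C)C#CCc1c(OC)cc(OC)cc1O/C=C1/C=C(C(C)C)CC[C@H]1C | intermediate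
11 | 1-{(E)-[(6R)-6-methyl-3-(propan-2-yl)cyclohex-2-en-1-ylidene]methoxy}-3,5-dimethoxy-2-(prop-2-yn-1-yl)benzene | C#CCc1c(OC)cc(OC)cc1O/C=C1/C=C(C(C)C)CC[C@H]1C | intermediate
12 | carbon monoxide | [C-]#[O+] | starting material
13 | spiro cyclopentenone (2R,3'S,6''R), C3=C1' enone, C2' ketone, C4H2 | C1c2c(OC)cc(OC)cc2O[C@@H]2C1=CC(=O)[C@@]21C=C(C(C)C)CC[C@H]1C | intermediate
14 | trimethylsilyl enol ether of 15 (C1'=C2'–OSiMe3) | C1c2c(OC)cc(OC)cc2O[C@@H]2[C@@]1(C)C=C(O[Si](C)(C)C)[C@@]21C=C(C(C)C)CC[C@H]1C | intermediate
15 | (2R,3R,3'S,6''R)-3-methyl cyclopentanone (C3–CH3 cis to C2–H, C2' ketone) | C1c2c(OC)cc(OC)cc2O[C@@H]2[C@@]1(C)CC(=O)[C@@]21C=C(C(C)C)CC[C@H]1C | intermediate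
16 | C2' hydrazone of 15 | C1c2c(OC)cc(OC)cc2O[C@@H]2[C@@]1(C)CC(=NN)[C@@]21C=C(C(C)C)CC[C@H]1C | intermediate
17 | (2R,3S,3'R,6''R)-5,7-dimethoxy-3-methyl tetracycle (C1'H2, C2'H2, C4H2) | C1c2c(OC)cc(OC)cc2O[C@@H]2[C@@]1(C)CC[C@@]21C=C(C(C)C)CC[C@H]1C | intermediate
18 | 4-hydroxy derivative of 17 (C4 epimers) | OC1c2c(OC)cc(OC)cc2O[C@@H]2[C@@]1(C)CC[C@@]21C=C(C(C)C)CC[C@H]1C | intermediate
19 | chroman-4-one, 4-oxo derivative of 17 | O=C1c2c(OC)cc(OC)cc2O[C@@H]2[C@@]1(C)CC[C@@]21C=C(C(C)C)CC[C@H]1C | intermediate
20 | 4-hydroxy-4-(2-methylpropyl) derivative of 17 (C4 epimers) | CC(C)CC1(O)c2c(OC)cc(OC)cc2O[C@@H]2[C@@]1(C)CC[C@@]21C=C(C(C)C)CC[C@H]1C | intermediate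
21 | (2R,3S,4R,3'R,6''R)-4-(2-methylpropyl)-5,7-dimethoxy tetracycle | CC(C)C[C@H]1c2c(OC)cc(OC)cc2O[C@@H]2[C@@]1(C)CC[C@@]21C=C(C(C)C)CC[C@H]1C | intermediate
22 | (2R,3S,4R,3'R,6''R)-5,7-dimethoxy-6,8-dicarbaldehyde | CC(C)C[C@H]1c2c(OC)c(C=O)c(OC)c(C=O)c2O[C@@H]2[C@@]1(C)CC[C@@]21C=C(C(C)C)CC[C@H]1C | intermediate
23 | CNP0121396.1, (2R,3S,4R,3'R,6''R)-5,7-dihydroxy-6,8-dicarbaldehyde | CC(C)C[C@H]1c2c(O)c(C=O)c(O)c(C=O)c2O[C@@H]2[C@@]1(C)CC[C@@]21C=C(C(C)C)CC[C@H]1C | target

**Step count**

Total: 16 steps. Longest linear sequence: 14 steps (5 → 23, steps 3–16); the arene branch (steps 1–2) joins at step 5.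

**Steps most likely to fail**

1. Step 9 (cyclocarbonylation). The rhodium may fail to undergo oxidative cyclisation at the fully substituted enol-ether carbon, so that the alkyne is consumed by oligomerisation or simple cycloisomerisation instead of carbonylative ring closure. The fallback uses the stoichiometric cobalt Pauson–Khand reaction, which is documented for arene-tethered enynes and for enol-ether alkenes. Setting out from 11, Co2(CO)8 in CH2Cl2 at room temperature would give the hexacarbonyldicobalt alkyne complex F1. Treatment with N-methylmorpholine N-oxide at 0 °C → rt should then induce alkene insertion on the same, less hindered alkene face and carbonyl insertion, and so come back to the route at 13.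

2. Step 14 (hydride delivery at C4). Facial selectivity may be poor or reversed, so that hydride enters on the cyclopentane side and the C4 epimer results. The fallback inverts the order in which carbon and hydrogen are attached at C4, so that the same facial preference then places the carbon substituent where hydride would have gone. Setting out from 17, DDQ in CH2Cl2/MeOH would give the C4 methyl ether F2. BF3·OEt2 and trimethyl(2-methylallyl)silane at −78 °C (Hosomi–Sakurai allylation of the C4 cation) would give the 4-(2-methylallyl) compound F3. Hydrogenation with H2 and RhCl(PPh3)3 should saturate only the 1,1-disubstituted alkene and return to the route at 21.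

3. Step 15 (twofold formylation). The chloro ether, TiCl4 or liberated HCl may attack the trisubstituted ring alkene, or the reaction may stall after the first formyl group has deactivated the arene. The fallback separates halogenation from carbonyl introduction. Setting out from 21, NBS (2.1 equiv) in MeCN at 0 °C would give the 6,8-dibromide F4, aromatic bromination of the trialkoxy arene being much faster than attack on the alkene. Double bromine–lithium exchange with t-BuLi (4.4 equiv) in THF at −78 °C followed by DMF should then come back to the route at 22.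

Further compounds
F1 | step 9 | hexacarbonyldicobalt complex of alkyne 11 (Co2(CO)6 bridging the C≡C bond) | COc1cc(OC)c(CC23[CH]4[Co]2(=C=O)(=C=O)(=C=O)[Co]34(=C=O)(=C=O)=C=O)c(O/C=C2/C=C(C(C)C)CC[C@H]2C)c1
F2 | step 14 | 4-methoxy derivative of 17 (C4 epimers) | COC1c2c(OC)cc(OC)cc2O[C@@H]2[C@@]1(C)CC[C@@]21C=C(C(C)C)CC[C@H]1C
F3 | step 14 | 4-(2-methylallyl) analogue of 21, C4–H cis to C3–CH3 | CC(=C)C[C@H]1c2c(OC)cc(OC)cc2O[C@@H]2[C@@]1(C)CC[C@@]21C=C(C(C)C)CC[C@H]1C
F4 | step 15 | 6,8-dibromo derivative of 21 | CC(C)C[C@H]1c2c(OC)c(Br)c(OC)c(Br)c2O[C@@H]2[C@@]1(C)CC[C@@]21C=C(C(C)C)CC[C@H]1C
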